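The ten-membered carbocycle is closed last, at the C3–C4 bond (germacrane numbering), by an intramolecular Negishi coupling. A fully acylated open-chain precursor carries a primary iodide at C3 and a (Z)-vinyl bromide at C4; zinc insertion and palladium catalysis then join the sp3 carbon to the sp2 carbon, forming the ring and the cis C4=C5 alkene with retention in one operation. The step exploits three rigid elements that fold the chain: the Z C4=C5 bromoalkene, the cis-in-ring C1=C10 enoate and the trans-fused C6–C7 γ-lactone. The C6–C9 stereotetrad comes from one asymmetric alkynylation, one Sharpless epoxidation and a lactone-forming epoxide opening.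

Key step: step 19

Remark: germacrane numbering is used for the target carbons: C1=C10 (C10 bears the ester carbon C14), C2, C3, C4 (bears methyl C15)=C5, C6 (lactone oxygen), C7, C8 and C9 (acyloxy), C11=C13 (methylidene), C12 (lactone carbonyl).
Remark: compounds 1, 2, 7, 11, 12, 15, 16 and 22, the ligand (R,R)-ProPhenol and D-(−)-diisopropyl tartrate are taken as purchasable.

Step 1
Reactants: 1 (R)-4-benzyl-3-propanoyl-1,3-oxazolidin-2-one; 2 acetaldehyde
Product: 4 (R)-4-benzyl-3-[(2R,3S)-3-hydroxy-2-methylbutanoyl]-1,3-oxazolidin-2-one, via boron enolate 3 (not isolated)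
Conditions: Bu2BOTf, iPr2NEt, CH2Cl2, −78 to 0 °C; then 2, −78 to 0 °C; pH 7 buffer, MeOH, H2O2
Reagents that add atoms: none
Why: Evans syn aldol reaction, in which the (Z)-boron enolate reacts through a Zimmerman–Traxler chair on the face away from the benzyl group and so sets C2 (R) and C3 (S) of the side chain in the syn relation.

Step 2
Reactants: 4 aldol adduct
Product: 5 (R)-4-benzyl-3-[(2R,3S)-3-[(tert-butyldimethylsilyl)oxy]-2-methylbutanoyl]-1,3-oxazolidin-2-one
Conditions: TBSOTf, 2,6-lutidine, CH2Cl2, 0 °C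
Reagents that add atoms: tert-butyldimethylsilyl triflate, CC(C)(C)[Si](C)(C)OS(=O)(=O)C(F)(F)F
Why: Silyl ether formation with a silyl triflate and a hindered base masks the secondary hydroxyl so that the acid cannot acylate itself later, and no stereocenter is touched.

Step 3
Reactants: 5 silylated imide
Product: 6 (2R,3S)-3-[(tert-butyldimethylsilyl)oxy]-2-methylbutanoic acid
Conditions: LiOH, H2O2, THF/H2O, 0 °C; Na2SO3; then HCl to pH 3
Reagents that add atoms: hydrogen peroxide, OO
Why: Hydroperoxide cleavage of the Evans auxiliary attacks the exocyclic imide carbonyl selectively and releases the acid without epimerization at C2.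

Step 4
Reactants: 7 methyl angelate, methyl (Z)-2-methylbut-2-enoate
Product: 8 (Z)-2-methylbut-2-en-1-ol
Conditions: iBu2AlH (2.2 equiv), CH2Cl2, −78 °C
Reagents that add atoms: none
Why: Hydride reduction of the conjugated ester at low temperature gives the allylic alcohol by 1,2-addition and leaves the Z alkene in place.

Step 5
Reactants: 8 (Z)-2-methylbut-2-en-1-ol
Product: 9 [(2R,3S)-2,3-dimethyloxiran-2-yl]methanol
Conditions: Ti(OiPr)4 (10 mol %), D-(−)-diisopropyl tartrate (12 mol %), t-BuOOH, 4 Å molecular sieves, CH2Cl2, −20 °C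
Reagents that add atoms: tert-butyl hydroperoxide, CC(C)(C)OO
Why: Sharpless asymmetric epoxidation, in which the D-(−)-tartrate complex delivers oxygen to the alkene face that gives the (2R,3S) epoxide while the cis relation of CH2OH and the C3 methyl is carried over from the Z alkene.

Step 6
Reactants: 9 epoxy alcohol
Product: 10 (2S,3S)-2,3-dimethyloxirane-2-carboxylic acid
Conditions: RuCl3 (2 mol %), NaIO4, CCl4/MeCN/H2O, rt
Reagents that add atoms: water, O
Why: Catalytic ruthenium tetroxide oxidation takes the primary alcohol through the aldehyde hydrate to the acid and leaves the epoxide, whose C2 is quaternary, unchanged.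

Step 7
Reactants: 11 methyl (triphenylphosphoranylidene)acetate; 12 3-[(tert-butyldimethylsilyl)oxy]propanal
Product: 14 methyl (Z)-5-[(tert-butyldimethylsilyl)oxy]-2-iodopent-2-enoate, via iodo ylide 13 (not isolated)
Conditions: NIS, CH2Cl2, −20 °C; then 12, −20 °C to rt
Reagents that add atoms: N-iodosuccinimide, O=C1CCC(=O)N1I
Why: Iodination of the stabilized ylide followed by Wittig olefination places the ester trans to the alkyl chain, which is the (Z)-α-iodoenoate.

Step 8
Reactants: 15 (E)-4,4-dimethoxybut-2-enal; 16 propyne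
Product: 18 (2E,4S)-1,1-dimethoxyhept-2-en-5-yn-4-ol, via propynylzinc 17 (not isolated)
Conditions: Me2Zn, (R,R)-ProPhenol (10 mol %), Ph3PO (20 mol %), toluene, 0 °C; then 15, 4 °C; aqueous NH4Cl
Reagents that add atoms: none
Why: Catalytic asymmetric alkynylation of an enal by a dinuclear zinc–ProPhenol complex should give the (S) carbinol (the future C6) by analogy with other unsaturated aldehydes, the antipodal ligand being used if the sense proves opposite, and the matched epoxidation of step 10 removes any minor enantiomer.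

Step 9
Reactants: 18 enynol
Product: 20 (2E,4S,5Z)-6-bromo-1,1-dimethoxyhepta-2,5-dien-4-ol, via cyclic vinylalanate 19 (not isolated)
Conditions: NaAlH2(OCH2CH2OMe)2 (Red-Al), THF, 0 °C to rt; then NBS, −78 °C
Reagents that add atoms: N-bromosuccinimide, O=C1CCC(=O)N1Br
Why: Hydroxyl-directed trans-hydroalumination of the propargylic alcohol puts hydride on C5 and aluminium on C4 in a five-membered alanate, and bromination with retention gives the (Z)-vinyl bromide without touching the carbinol center.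

Step 10
Reactants: 20 bromo dienol
Product: 21 (1R,2Z)-3-bromo-1-[(2R,3S)-3-(dimethoxymethyl)oxiran-2-yl]but-2-en-1-ol
Conditions: Ti(OiPr)4 (20 mol %), D-(−)-diisopropyl tartrate (24 mol %), t-BuOOH, 4 Å molecular sieves, CH2Cl2, −20 °C
Reagents that add atoms: tert-butyl hydroperoxide, CC(C)(C)OO
Why: Sharpless epoxidation of a secondary allylic alcohol in its matched mode epoxidizes the E C7=C8 alkene on the face erythro to the carbinol and so sets C7 and C8, while the bromoalkene stays untouched because it is electron-poor, carries a cis substituent and is the mismatched alkene.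

Step 11
Reactants: 21 epoxy alcohol; 22 2-(diethoxyphosphoryl)acetic acid
Product: 23 (1R,2Z)-3-bromo-1-[(2R,3S)-3-(dimethoxymethyl)oxiran-2-yl]but-2-en-1-yl 2-(diethoxyphosphoryl)acetate
Conditions: DCC, DMAP (5 mol %), CH2Cl2, 0 °C to rt
Reagents that add atoms: none
Why: Steglich esterification of the secondary alcohol tethers the future C11–C12 unit to the C6 oxygen without affecting any stereocenter.

Step 12
Reactants: 23 phosphonoacetate
Product: 25 (4R,5S)-5-[(Z)-2-bromoprop-1-en-1-yl]-4-[(1S)-1-hydroxy-2,2-dimethoxyethyl]-3-methylideneoxolan-2-one, via α-phosphono lactone 24 (not isolated)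
Conditions: LiN(SiMe3)2 (1.05 equiv), THF, −78 to 45 °C; then (CH2O)n, 0 °C to rt
Reagents that add atoms: formaldehyde (from paraformaldehyde), C=O
Why: The phosphonate-stabilized carbanion opens the epoxide at C7 in a 5-exo-tet SN2 step with inversion, which closes the trans γ-lactone and frees the C8 hydroxyl with retention, and the phosphonate anion that results undergoes Horner–Wadsworth–Emmons methylenation with formaldehyde.

Step 13
Reactants: 25 hydroxy lactone; 10 (2S,3S)-2,3-dimethyloxirane-2-carboxylic acid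
Product: 27 (1S)-1-[(2S,3S)-2-[(Z)-2-bromoprop-1-en-1-yl]-4-methylidene-5-oxooxolan-3-yl]-2,2-dimethoxyethyl (2S,3S)-2,3-dimethyloxirane-2-carboxylate, via mixed anhydride 26 (not isolated)
Conditions: 2,4,6-trichlorobenzoyl chloride, Et3N, THF, rt; then 25, DMAP, toluene, rt to 50 °C
Reagents that add atoms: none
Why: Yamaguchi esterification joins the hindered α-quaternary acid to the only free hydroxyl (C8) with retention at that center.

Step 14
Reactants: 27 acetal
Product: 28 (1S)-1-[(2S,3S)-2-[(Z)-2-bromoprop-1-en-1-yl]-4-methylidene-5-oxooxolan-3-yl]-2-oxoethyl (2S,3S)-2,3-dimethyloxirane-2-carboxylate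
Conditions: LiBF4, MeCN/H2O (50:1), rt
Reagents that add atoms: water, O
Why: Mild Lewis-acid hydrolysis of the dimethyl acetal frees the C9 aldehyde under conditions too weak to open the electron-poor epoxy ester or to epimerize C8.

Step 15
Reactants: 28 aldehyde; 14 methyl (Z)-5-[(tert-butyldimethylsilyl)oxy]-2-iodopent-2-enoate
Product: 29 methyl (2E)-2-[(1R,2S)-2-[(2S,3S)-2-[(Z)-2-bromoprop-1-en-1-yl]-4-methylidene-5-oxooxolan-3-yl]-2-{[(2S,3S)-2,3-dimethyloxirane-2-carbonyl]oxy}-1-hydroxyethyl]-5-[(tert-butyldimethylsilyl)oxy]pent-2-enoate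
Conditions: CrCl2 (6 equiv), NiCl2 (0.5 mol %), 14 (2.5 equiv), DMSO, rt
Reagents that add atoms: none
Why: Nozaki–Hiyama–Kishi coupling, in which nickel inserts into the activated C–I bond far faster than into the vinyl bromide, the alkenylchromium adds with retention of the alkene geometry, and polar Felkin–Anh attack anti to the C8 acyloxy group sets C9 (R) in the 8,9-anti relation.

Step 16
Reactants: 29 C9 alcohol; 6 (2R,3S)-3-[(tert-butyldimethylsilyl)oxy]-2-methylbutanoic acid
Product: 31 methyl (2E)-2-[(1R,2S)-2-[(2S,3S)-2-[(Z)-2-bromoprop-1-en-1-yl]-4-methylidene-5-oxooxolan-3-yl]-1-{[(2R,3S)-3-[(tert-butyldimethylsilyl)oxy]-2-methylbutanoyl]oxy}-2-{[(2S,3S)-2,3-dimethyloxirane-2-carbonyl]oxy}ethyl]-5-[(tert-butyldimethylsilyl)oxy]pent-2-enoate, via mixed anhydride 30 (not isolated)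
Conditions: 2,4,6-trichlorobenzoyl chloride, Et3N, THF, rt; then 29, DMAP, toluene, 0 °C to rt
Reagents that add atoms: none
Why: Yamaguchi esterification acylates the C9 hydroxyl with retention, and the neighbouring α-quaternary C8 ester is too hindered to migrate at a competitive rate.

Step 17
Reactants: 31 bis-silyl ether
Product: 32 methyl (2E)-2-[(1R,2S)-2-[(2S,3S)-2-[(Z)-2-bromoprop-1-en-1-yl]-4-methylidene-5-oxooxolan-3-yl]-1-{[(2R,3S)-3-[(tert-butyldimethylsilyl)oxy]-2-methylbutanoyl]oxy}-2-{[(2S,3S)-2,3-dimethyloxirane-2-carbonyl]oxy}ethyl]-5-hydroxypent-2-enoate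
Conditions: HF·pyridine, pyridine, THF, 0 °C
Reagents that add atoms: none
Why: Buffered fluoride desilylation cleaves the unhindered primary silyl ether at C3 much faster than the secondary silyl ether of the side chain.

Step 18
Reactants: 32 primary alcohol
Product: 33 methyl (2E)-2-[(1R,2S)-2-[(2S,3S)-2-[(Z)-2-bromoprop-1-en-1-yl]-4-methylidene-5-oxooxolan-3-yl]-1-{[(2R,3S)-3-[(tert-butyldimethylsilyl)oxy]-2-methylbutanoyl]oxy}-2-{[(2S,3S)-2,3-dimethyloxirane-2-carbonyl]oxy}ethyl]-5-iodopent-2-enoate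
Conditions: I2, PPh3, imidazole, CH2Cl2, 0 °C
Reagents that add atoms: iodine, II
Why: Appel-type iodination converts the primary alcohol into the iodide under nearly neutral conditions that spare the esters, the epoxide and the methylidene lactone.

Step 19
Reactants: 33 iodide
Product: 35 methyl (3aS,4S,5R,6E,10Z,11aR)-5-{[(2R,3S)-3-[(tert-butyldimethylsilyl)oxy]-2-methylbutanoyl]oxy}-4-{[(2S,3S)-2,3-dimethyloxirane-2-carbonyl]oxy}-10-methyl-3-methylidene-2-oxo-3a,4,5,8,9,11a-hexahydrocyclodeca[b]furan-6-carboxylate, via alkylzinc iodide 34 (not isolated)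
Conditions: Zn dust (activated with BrCH2CH2Br and Me3SiCl), LiCl, THF, 35 °C; then slow addition (syringe pump) to Pd2(dba)3 (5 mol %), SPhos (12 mol %), THF/NMP, 45 °C, 1 mM
Reagents that add atoms: none
Why: Zinc inserts into the primary C3–I bond to give alkylzinc iodide 34; zerovalent palladium then adds oxidatively to the C4–Br bond with retention, intramolecular transmetalation gives an alkyl(alkenyl) complex of divalent palladium, and reductive elimination forms the C3–C4 bond (intramolecular Negishi coupling). The closest known reaction types are the Negishi coupling of primary alkylzinc halides with alkenyl halides and B-alkyl Suzuki–Miyaura macrocyclizations. The ten-membered carbocycle closes by reductive elimination from an eleven-membered palladacycle, a 10-endo closure in which both carbons of the C4=C5 alkene end up inside the new ring. No stereocenter is created: the cis (Z) C4=C5 geometry is inherited from the vinyl bromide, and C6–C9 and both side chains are untouched under these neutral conditions. The step needs cyclization to outrun oligomerization, β-hydride elimination, ionization of the allylic C9 ester and Heck-type insertion of the C11=C13 methylidene; high dilution with slow addition, a bulky biaryl phosphine that accelerates reductive elimination, and the strained bridged ring that a Heck insertion would require take care of these. The substrate itself secures the rest: the Z bromoalkene, the cis C1=C10 enoate and the trans-fused lactone hold C3 near C4, and zinc reacts only with the alkyl iodide while palladium reacts with the vinyl bromide.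

Step 20
Reactants: 35 silylated macrocycle
Product: 36 CNP0135583.1, methyl (3aS,4S,5R,6E,10Z,11aR)-4-{[(2S,3S)-2,3-dimethyloxirane-2-carbonyl]oxy}-5-{[(2R,3S)-3-hydroxy-2-methylbutanoyl]oxy}-10-methyl-3-methylidene-2-oxo-3a,4,5,8,9,11a-hexahydrocyclodeca[b]furan-6-carboxylate
Conditions: HF·pyridine, THF, 0 °C to rt
Reagents that add atoms: none
Why: Fluoride desilylation under buffered acidic conditions frees the side-chain hydroxyl without base, so acyl migration, epoxide opening and addition to the methylidene lactone should be avoided.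

Compound list
1 | (R)-4-benzyl-3-propanoyl-1,3-oxazolidin-2-one | O=C1OC[C@@H](Cc2ccccc2)N1C(=O)CC | starting material
2 | acetaldehyde | CC=O | starting material
3 | dibutylboron (Z)-enolate of 1 | O=C1OC[C@@H](Cc2ccccc2)N1/C(OB(CCCC)CCCC)=C/C | intermediate (not isolated)
4 | (R)-4-benzyl-3-[(2R,3S)-3-hydroxy-2-methylbutanoyl]-1,3-oxazolidin-2-one | O=C1OC[C@@H](Cc2ccccc2)N1C(=O)[C@H](C)[C@H](C)O | intermediate
5 | (R)-4-benzyl-3-[(2R,3S)-3-[(tert-butyldimethylsilyl)oxy]-2-methylbutanoyl]-1,3-oxazolidin-2-one | O=C1OC[C@@H](Cc2ccccc2)N1C(=O)[C@H](C)[C@H](C)O[Si](C)(C)C(C)(C)C | intermediate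
6 | (2R,3S)-3-[(tert-butyldimethylsilyl)oxy]-2-methylbutanoic acid | OC(=O)[C@H](C)[C@H](C)O[Si](C)(C)C(C)(C)C | intermediate
7 | methyl angelate, methyl (Z)-2-methylbut-2-enoate | C/C=C(/C)C(=O)OC | starting material
8 | (Z)-2-methylbut-2-en-1-ol | C/C=C(/C)CO | intermediate
9 | [(2R,3S)-2,3-dimethyloxiran-2-yl]methanol | OC[C@@]1(C)O[C@H]1C | intermediate
10 | (2S,3S)-2,3-dimethyloxirane-2-carboxylic acid | OC(=O)[C@@]1(C)O[C@H]1C | intermediate
11 | methyl (triphenylphosphoranylidene)acetate | COC(=O)C=P(c1ccccc1)(c1ccccc1)c1ccccc1 | starting material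
12 | 3-[(tert-butyldimethylsilyl)oxy]propanal | O=CCCO[Si](C)(C)C(C)(C)C | starting material
13 | methyl 2-iodo-2-(triphenylphosphoranylidene)acetate | COC(=O)C(I)=P(c1ccccc1)(c1ccccc1)c1ccccc1 | intermediate (not isolated)
14 | methyl (Z)-5-[(tert-butyldimethylsilyl)oxy]-2-iodopent-2-enoate | COC(=O)/C(I)=C/CCO[Si](C)(C)C(C)(C)C | intermediate
15 | (E)-4,4-dimethoxybut-2-enal | O=C/C=C/C(OC)OC | starting material
16 | propyne | CC#C | starting material
17 | methyl(prop-1-yn-1-yl)zinc | C[Zn]C#CC | intermediate (not isolated)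
18 | (2E,4S)-1,1-dimethoxyhept-2-en-5-yn-4-ol | CC#C[C@@H](O)/C=C/C(OC)OC | intermediate
19 | sodium (5S)-5-[(E)-3,3-dimethoxyprop-1-en-1-yl]-2,2-bis(2-methoxyethoxy)-3-methyl-2,5-dihydro-1,2-oxaaluminol-2-uide (cyclic vinylalanate) | CC1=C[C@H](/C=C/C(OC)OC)O[Al-]1(OCCOC)OCCOC.[Na+] | intermediate (not isolated)
20 | (2E,4S,5Z)-6-bromo-1,1-dimethoxyhepta-2,5-dien-4-ol | C/C(Br)=C/[C@@H](O)/C=C/C(OC)OC | intermediate
21 | (1R,2Z)-3-bromo-1-[(2R,3S)-3-(dimethoxymethyl)oxiran-2-yl]but-2-en-1-ol | C/C(Br)=C/[C@@H](O)[C@H]1O[C@@H]1C(OC)OC | intermediate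
22 | 2-(diethoxyphosphoryl)acetic acid | OC(=O)CP(=O)(OCC)OCC | starting material
23 | (1R,2Z)-3-bromo-1-[(2R,3S)-3-(dimethoxymethyl)oxiran-2-yl]but-2-en-1-yl 2-(diethoxyphosphoryl)acetate | C/C(Br)=C/[C@@H](OC(=O)CP(=O)(OCC)OCC)[C@H]1O[C@@H]1C(OC)OC | intermediate
24 | diethyl [(4R,5S)-5-[(Z)-2-bromoprop-1-en-1-yl]-4-[(1S)-1-hydroxy-2,2-dimethoxyethyl]-2-oxooxolan-3-yl]phosphonate (both C3 epimers) | CCOP(=O)(OCC)C1C(=O)O[C@H](/C=C(/C)Br)[C@H]1[C@H](O)C(OC)OC | intermediate (not isolated)
25 | (4R,5S)-5-[(Z)-2-bromoprop-1-en-1-yl]-4-[(1S)-1-hydroxy-2,2-dimethoxyethyl]-3-methylideneoxolan-2-one | C=C1C(=O)O[C@H](/C=C(/C)Br)[C@H]1[C@H](O)C(OC)OC | intermediate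
26 | (2S,3S)-2,3-dimethyloxirane-2-carboxylic 2,4,6-trichlorobenzoic anhydride | O=C(OC(=O)c1c(Cl)cc(Cl)cc1Cl)[C@@]1(C)O[C@H]1C | intermediate (not isolated)
27 | (1S)-1-[(2S,3S)-2-[(Z)-2-bromoprop-1-en-1-yl]-4-methylidene-5-oxooxolan-3-yl]-2,2-dimethoxyethyl (2S,3S)-2,3-dimethyloxirane-2-carboxylate | C=C1C(=O)O[C@H](/C=C(/C)Br)[C@H]1[C@H](OC(=O)[C@@]2(C)O[C@H]2C)C(OC)OC | intermediate
28 | (1S)-1-[(2S,3S)-2-[(Z)-2-bromoprop-1-en-1-yl]-4-methylidene-5-oxooxolan-3-yl]-2-oxoethyl (2S,3S)-2,3-dimethyloxirane-2-carboxylate | C=C1C(=O)O[C@H](/C=C(/C)Br)[C@H]1[C@H](OC(=O)[C@@]2(C)O[C@H]2C)C=O | intermediate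
29 | methyl (2E)-2-[(1R,2S)-2-[(2S,3S)-2-[(Z)-2-bromoprop-1-en-1-yl]-4-methylidene-5-oxooxolan-3-yl]-2-{[(2S,3S)-2,3-dimethyloxirane-2-carbonyl]oxy}-1-hydroxyethyl]-5-[(tert-butyldimethylsilyl)oxy]pent-2-enoate | C=C1C(=O)O[C@H](/C=C(/C)Br)[C@H]1[C@H](OC(=O)[C@@]2(C)O[C@H]2C)[C@H](O)/C(C(=O)OC)=C\CCO[Si](C)(C)C(C)(C)C | intermediate
30 | (2R,3S)-3-[(tert-butyldimethylsilyl)oxy]-2-methylbutanoic 2,4,6-trichlorobenzoic anhydride | O=C(OC(=O)c1c(Cl)cc(Cl)cc1Cl)[C@H](C)[C@H](C)O[Si](C)(C)C(C)(C)C | intermediate (not isolated)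
31 | methyl (2E)-2-[(1R,2S)-2-[(2S,3S)-2-[(Z)-2-bromoprop-1-en-1-yl]-4-methylidene-5-oxooxolan-3-yl]-1-{[(2R,3S)-3-[(tert-butyldimethylsilyl)oxy]-2-methylbutanoyl]oxy}-2-{[(2S,3S)-2,3-dimethyloxirane-2-carbonyl]oxy}ethyl]-5-[(tert-butyldimethylsilyl)oxy]pent-2-enoate | C=C1C(=O)O[C@H](/C=C(/C)Br)[C@H]1[C@H](OC(=O)[C@@]2(C)O[C@H]2C)[C@H](OC(=O)[C@H](C)[C@H](C)O[Si](C)(C)C(C)(C)C)/C(C(=O)OC)=C\CCO[Si](C)(C)C(C)(C)C | intermediate
32 | the 5-hydroxypent-2-enoate corresponding to 31 (primary alcohol at C3) | C=C1C(=O)O[C@H](/C=C(/C)Br)[C@H]1[C@H](OC(=O)[C@@]2(C)O[C@H]2C)[C@H](OC(=O)[C@H](C)[C@H](C)O[Si](C)(C)C(C)(C)C)/C(C(=O)OC)=C\CCO | intermediate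
33 | the 5-iodopent-2-enoate corresponding to 31 (primary iodide at C3, (Z)-vinyl bromide at C4) | C=C1C(=O)O[C@H](/C=C(/C)Br)[C@H]1[C@H](OC(=O)[C@@]2(C)O[C@H]2C)[C@H](OC(=O)[C@H](C)[C@H](C)O[Si](C)(C)C(C)(C)C)/C(C(=O)OC)=C\CCI | intermediate
34 | alkylzinc iodide of 33 (C3–ZnI) | C=C1C(=O)O[C@H](/C=C(/C)Br)[C@H]1[C@H](OC(=O)[C@@]2(C)O[C@H]2C)[C@H](OC(=O)[C@H](C)[C@H](C)O[Si](C)(C)C(C)(C)C)/C(C(=O)OC)=C\CC[Zn]I | intermediate (not isolated)
35 | methyl (3aS,4S,5R,6E,10Z,11aR)-5-{[(2R,3S)-3-[(tert-butyldimethylsilyl)oxy]-2-methylbutanoyl]oxy}-4-{[(2S,3S)-2,3-dimethyloxirane-2-carbonyl]oxy}-10-methyl-3-methylidene-2-oxo-3a,4,5,8,9,11a-hexahydrocyclodeca[b]furan-6-carboxylate | C=C1C(=O)O[C@@H]2/C=C(/C)CC/C=C(/C(=O)OC)[C@@H](OC(=O)[C@H](C)[C@H](C)O[Si](C)(C)C(C)(C)C)[C@@H](OC(=O)[C@@]3(C)O[C@H]3C)[C@@H]12 | intermediate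
36 | CNP0135583.1, methyl (3aS,4S,5R,6E,10Z,11aR)-4-{[(2S,3S)-2,3-dimethyloxirane-2-carbonyl]oxy}-5-{[(2R,3S)-3-hydroxy-2-methylbutanoyl]oxy}-10-methyl-3-methylidene-2-oxo-3a,4,5,8,9,11a-hexahydrocyclodeca[b]furan-6-carboxylate | C=C1C(=O)O[C@@H]2/C=C(/C)CC/C=C(/C(=O)OC)[C@@H](OC(=O)[C@H](C)[C@H](C)O)[C@@H](OC(=O)[C@@]3(C)O[C@H]3C)[C@@H]12 | target

Total step count: 20. Longest linear sequence: 13 steps (steps 8 to 20, from 15).

Steps most likely to fail

Step 19. What may go wrong: oligomerization or protodezincation instead of ring closure, and ionization of the allylic C9 ester by zerovalent palladium. The fallback closes the ring before the C9 hydroxyl is acylated, so that no allylic ester is present. It sets out from 29: the primary silyl ether is cleaved (HF·pyridine, pyridine, THF, 0 °C) to diol F1, and the primary hydroxyl alone is converted into the iodide (I2, PPh3, imidazole, 0 °C) to give iodo alcohol F2. Zinc insertion then gives alkylzinc iodide F3, which a hindered secondary alcohol should protonate only slowly. The same slow-addition palladium protocol closes the C3–C4 bond to macrocyclic alcohol F4, and Yamaguchi acylation of its C9 hydroxyl with 6 gives 35, where the route is rejoined.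

Step 12. What may go wrong: the tethered phosphonate anion fails to open the epoxide at C7 because of the unfavourable ester conformer, or the liberated C8 alkoxide attacks phosphorus or the lactone. The fallback uses a softer β-keto ester nucleophile and a deacylative methylenation. It sets out from 21: 2,2,6-trimethyl-4H-1,3-dioxin-4-one (toluene, 110 °C) gives acetoacetate F5, and NaH (THF, 0 °C to rt) closes the lactone by the same 5-exo opening to 3-acetyl lactone F6. LiN(SiMe3)2 and paraformaldehyde (THF, −78 °C to rt) then effect retro-Claisen methylenation, which comes back to the route at 25.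

Step 15. What may go wrong: poor facial selectivity at C9, insertion of nickel into the C4–Br bond followed by cyclization onto the aldehyde, or erosion of the enoate geometry through an allenolate. The fallback is a polar addition free of nickel and chromium. It sets out from 14: iodine–magnesium exchange (iPrMgCl·LiCl, THF, −78 °C) gives alkenylmagnesium chloride F7, to which aldehyde 28 is added at −78 °C. Felkin–Anh addition should then give 29, where the route is rejoined.

Further compounds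
F1 | step 19 | methyl (2E)-2-[(1R,2S)-2-[(2S,3S)-2-[(Z)-2-bromoprop-1-en-1-yl]-4-methylidene-5-oxooxolan-3-yl]-2-{[(2S,3S)-2,3-dimethyloxirane-2-carbonyl]oxy}-1-hydroxyethyl]-5-hydroxypent-2-enoate (diol) | C=C1C(=O)O[C@H](/C=C(/C)Br)[C@H]1[C@H](OC(=O)[C@@]2(C)O[C@H]2C)[C@H](O)/C(C(=O)OC)=C\CCO
F2 | step 19 | the 5-iodopent-2-enoate corresponding to F1 (iodo alcohol) | C=C1C(=O)O[C@H](/C=C(/C)Br)[C@H]1[C@H](OC(=O)[C@@]2(C)O[C@H]2C)[C@H](O)/C(C(=O)OC)=C\CCI
F3 | step 19 | alkylzinc iodide of F2 | C=C1C(=O)O[C@H](/C=C(/C)Br)[C@H]1[C@H](OC(=O)[C@@]2(C)O[C@H]2C)[C@H](O)/C(C(=O)OC)=C\CC[Zn]I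
F4 | step 19 | methyl (3aS,4S,5R,6E,10Z,11aR)-4-{[(2S,3S)-2,3-dimethyloxirane-2-carbonyl]oxy}-5-hydroxy-10-methyl-3-methylidene-2-oxo-3a,4,5,8,9,11a-hexahydrocyclodeca[b]furan-6-carboxylate (macrocyclic alcohol) | C=C1C(=O)O[C@@H]2/C=C(/C)CC/C=C(/C(=O)OC)[C@@H](O)[C@@H](OC(=O)[C@@]3(C)O[C@H]3C)[C@@H]12
F5 | step 12 | (1R,2Z)-3-bromo-1-[(2R,3S)-3-(dimethoxymethyl)oxiran-2-yl]but-2-en-1-yl 3-oxobutanoate (acetoacetate) | C/C(Br)=C/[C@@H](OC(=O)CC(C)=O)[C@H]1O[C@@H]1C(OC)OC
F6 | step 12 | (4R,5S)-3-acetyl-5-[(Z)-2-bromoprop-1-en-1-yl]-4-[(1S)-1-hydroxy-2,2-dimethoxyethyl]oxolan-2-one (3-acetyl lactone, both C3 epimers) | CC(=O)C1C(=O)O[C@H](/C=C(/C)Br)[C@H]1[C@H](O)C(OC)OC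
F7 | step 15 | chloro[(1Z)-4-[(tert-butyldimethylsilyl)oxy]-1-(methoxycarbonyl)but-1-en-1-yl]magnesium (alkenylmagnesium chloride) | COC(=O)/C([Mg]Cl)=C/CCO[Si](C)(C)C(C)(C)C
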